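Slowness is the first suspicion on this flask, where a single-handed catalyst turns a racemate and a partner into product while a racemization catalyst interconverts the two substrate hands, and the earlier runs show whether waiting pays.

| flask | left-handed substrate | right-handed substrate | partner | free catalyst | racemization catalyst | impurity | remark | time |
|---|---|---|---|---|---|---|---|---|
| ochre | 13 mM | 13 mM | 4 equiv | 2.8 mol% | 2 mol% | 60 µM | run made earlier |  |
| amber | 30 mM | 30 mM | 4 equiv | 2.8 mol% | 2 mol% | 60 µM | run made earlier |  |
| grey | 20 mM | 20 mM | 4 equiv | 2.8 mol% | 1 mol% | 60 µM | run made earlier |  |
| flask | 20 mM | 20 mM | 4.00 equiv | 2.8 mol% | 2 mol% | 60 µM |  | 15 h |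

- ochre (time / h: left-handed substrate / %, right-handed substrate / %): 1.33: 50, 50; 2.00: 44, 43; 3.00: 43, 49; 5.00: 46, 46; 8.00: 45, 47; 12.0: 45, 44; 20.0: 46, 46
- amber (time / h: left-handed substrate / %, right-handed substrate / %): 2.50: 29, 31; 5.00: 27, 29; 8.00: 28, 28; 10.0: 32, 31; 12.0: 32, 28; 15.0: 31, 31; 20.0: 30, 27
- grey (time / h: left-handed substrate / %, right-handed substrate / %): 1.50: 40, 43; 5.00: 35, 41; 8.00: 40, 42; 12.0: 37, 38; 20.0: 41, 40

(standard deviation of a reading: 1.5 percentage points)

- free catalyst is single-handed; left-handed substrate and right-handed substrate are mirror images of each other, charged as a racemate, each of them at the stated concentration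
- an excess is the difference of the two amounts in percent of their sum
- an excess is below zero if the other one leads

- part of the left-handed substrate and right-handed substrate charged together that has reacted at 15 h
- excess of left-handed product over right-handed product in the product at 15 h
- excess of right-handed substrate over left-handed substrate among what is left of the two at 15 h

Two chemists read these runs. The first holds that the flask is merely slow: grey, at the flask's concentration, had 83.0% of its substrate left at 1.50 h, so a steady first-order loss gives 84.5% reacted at 15 h.

The second, whose reckoning I adopt, answers that grey still reads 81.0% at 20.0 h, more than the 8.34% that curve allows, so these runs stall on a plateau. Substrate loss is pseudo-first-order in [partner][free catalyst], and if both fade on their own clocks, the plateau depends on their charges. She takes the dose as [partner]·([free catalyst] − [impurity]) at charge, assuming the impurity removes catalyst one for one. Her stall constant K is −ln(plateau fraction) per unit dose 5530 M⁻², read from amber's last 5 readings. Ochre's last 5 give 5690 M⁻², a separate reading of the same constant.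

The flask's dose of 4.00 × 10⁻⁵ M^2 then gives 19.8% reacted. The slow view keeps the time before grey's first reading; in the repeat, watch the plateau's height from the first hours. The substrate hands can part early, for grey reads 35% and 41% at 5.00 h, but ochre, at the flask's racemization loading, reads 46% and 46% at 20.0 h, so I expect eS near zero at 15 h, and the substrate readings say little about eP.

The forecast gives c 20% (16% to 24%), eP 35% (3% to 85%) and eS 0.7% (−1.5% to 3%), holding that “the catalyst dies early and the end point matters, not the time”.

The flask gives c 21.1%, which is 1.3 percentage points above my reckoning, with eP 36.3% and eS 0.00882%, and a reading at 150 h instead of 15 h changes neither c nor eP .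

    free catalyst → spent catalyst B (k = 0.620 h⁻¹)
    left-handed substrate + racemization catalyst ⇌ right-handed substrate + racemization catalyst, rate k2*[racemization catalyst]*[left-handed substrate] forward; the back reaction follows from the equilibrium constant (k = 630 M⁻¹ h⁻¹)
    partner → decomposed reagent (k = 0.470 h⁻¹)
    partner + free catalyst + right-handed substrate → free catalyst + right-handed product (k = 4300 M⁻² h⁻¹)
    free catalyst + impurity → spent catalyst A (k = 5.50 × 10⁵ M⁻¹ h⁻¹)
    partner + free catalyst + left-handed substrate → free catalyst + left-handed product (k = 9800 M⁻² h⁻¹)

A neighbouring flask carries 4.8 mol% of free catalyst, with everything else as in the recipe. Its dose is 7.20 × 10⁻⁵ M^2, 1.80 times the flask's, so K gives 32.8% reacted at 15 h. That neighbour gives c 33.2% and eP 34.4%, and its left-handed substrate and right-handed substrate end at 33.4% and 33.4%.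

All runs were generated by integration with made-up constants; scatter was added.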